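**Retrosynthetic overview**

1. Key disconnection: C1–C15, the bond between the ring carbinol carbon and the side-chain methine. It is made by a stereospecific lithiation–borylation–oxidation that unites the C17 macrocyclic (S)-benzoate 22 with the C8 (R)-sec-alkyl boronic ester 33 and returns the tertiary OH from boron.
2. Enabling feature: C1 is the only oxygen-bearing sp3 carbon of the 14-membered carbocycle and carries, besides O, only the two ring CH2 arms (C2, C14) and C15. It can therefore be traced back to a ring CH–O ester whose oxygen first directs lithiation of C1–H and then leaves; the three trisubstituted ring alkenes (C3=C4 Z, C7=C8 E, C11=C12 E) tolerate sBuLi and H2O2.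
3. Ring: the single 14-membered ring is closed before the key step at C5–C6 by intramolecular alkylation of an allylic sulfone anion with a (Z)-allylic chloride. C1 is set earlier, while its two arms are still very different, by Noyori hydrogenation of a β-keto ester; C3=C4 comes from a Still–Gennari olefination, C7=C8 and C11=C12 from geraniol.
4. Side chain: cross-metathesis fixes the (E)-allylic alcohol, and a sparteine-controlled one-carbon homologation of a primary boronic ester sets C15.

Key step: step 22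

Remark: locants used throughout are C1 = ring carbinol carbon, C2–C14 = remaining ring carbons (methyls on C4, C8, C12), C15 = side-chain methine; the neopentyl glycol boronic ester 25 is assumed not to be a stock item and is made in step 17.

**Route**

Step 1
Reactants: 1 geraniol
Product: 2 geranyl 4-methoxybenzyl ether
Conditions: NaH, PMBCl, Bu4NI (cat.), THF, 0 °C → rt
Reagents that add atoms: 4-methoxybenzyl chloride, COc1ccc(CCl)cc1
Why: Williamson etherification of the primary allylic alkoxide protects the future C6 oxygen in a form that survives the dianion, hydrogenation and silylation steps.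

Step 2
Reactants: 2 geranyl 4-methoxybenzyl ether
Product: 3 (2E,6E)-8-[(4-methoxybenzyl)oxy]-2,6-dimethylocta-2,6-dien-1-ol
Conditions: SeO2 (cat.), tBuOOH, salicylic acid (cat.), CH2Cl2, 0 °C → rt
Reagents that add atoms: tert-butyl hydroperoxide, CC(C)(C)OO
Why: Riley allylic oxidation (ene reaction then [2,3]-sigmatropic shift) should oxidise the (E)-methyl group of the more electron-rich terminal alkene, which fixes the later C11=C12 (E) geometry.

Step 3
Reactants: 3 (2E,6E)-8-[(4-methoxybenzyl)oxy]-2,6-dimethylocta-2,6-dien-1-ol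
Product: 4 1-({[(2E,6E)-8-bromo-3,7-dimethylocta-2,6-dien-1-yl]oxy}methyl)-4-methoxybenzene
Conditions: CBr4, PPh3, CH2Cl2, 0 °C
Reagents that add atoms: carbon tetrabromide, BrC(Br)(Br)Br
Why: Appel bromination of a primary allylic alcohol proceeds by SN2 at CH2 without allylic transposition.

Step 4
Reactants: 4 1-({[(2E,6E)-8-bromo-3,7-dimethylocta-2,6-dien-1-yl]oxy}methyl)-4-methoxybenzene; 5 methyl acetoacetate
Product: 7 methyl (6E,10E)-12-[(4-methoxybenzyl)oxy]-6,10-dimethyl-3-oxododeca-6,10-dienoate, via methyl acetoacetate dianion 6 (not isolated)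
Conditions: 5, NaH, THF, 0 °C; nBuLi, 0 °C; then 4, 0 °C → rt
Reagents that add atoms: none
Why: γ-Alkylation of the acetoacetate dianion: the more basic terminal carbanion should attack the primary allylic bromide by SN2 and form the C13–C14 bond.

Step 5
Reactants: 7 methyl (6E,10E)-12-[(4-methoxybenzyl)oxy]-6,10-dimethyl-3-oxododeca-6,10-dienoate
Product: 8 methyl (3R,6E,10E)-3-hydroxy-12-[(4-methoxybenzyl)oxy]-6,10-dimethyldodeca-6,10-dienoate
Conditions: H2 (4 atm), [RuCl2((R)-BINAP)]2·NEt3 (cat.), MeOH, 50 °C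
Reagents that add atoms: none
Why: Noyori asymmetric hydrogenation of a β-keto ester: ester chelation to ruthenium lets (R)-BINAP deliver hydride to one carbonyl face and set C1 (3R here) while its two substituents are still a CH2CO2Me group and an alkyl chain, and the trisubstituted alkenes are not reduced by this catalyst.

Step 6
Reactants: 8 methyl (3R,6E,10E)-3-hydroxy-12-[(4-methoxybenzyl)oxy]-6,10-dimethyldodeca-6,10-dienoate
Product: 9 methyl (3R,6E,10E)-3-[(tert-butyldimethylsilyl)oxy]-12-[(4-methoxybenzyl)oxy]-6,10-dimethyldodeca-6,10-dienoate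
Conditions: TBSCl, imidazole, DMF, rt
Reagents that add atoms: tert-butyldimethylsilyl chloride, CC(C)(C)[Si](C)(C)Cl
Why: Silylation of the secondary alcohol prevents β-elimination and retro-aldol chemistry in the later aldehyde and carbanion steps.

Step 7
Reactants: 9 methyl (3R,6E,10E)-3-[(tert-butyldimethylsilyl)oxy]-12-[(4-methoxybenzyl)oxy]-6,10-dimethyldodeca-6,10-dienoate
Product: 10 methyl (3R,6E,10E)-3-[(tert-butyldimethylsilyl)oxy]-12-hydroxy-6,10-dimethyldodeca-6,10-dienoate
Conditions: DDQ, CH2Cl2/pH 7 buffer, 0 °C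
Reagents that add atoms: none
Why: Oxidative cleavage of the 4-methoxybenzyl ether by DDQ frees the primary allylic alcohol and leaves the silyl ether, the ester and the alkenes untouched.

Step 8
Reactants: 10 methyl (3R,6E,10E)-3-[(tert-butyldimethylsilyl)oxy]-12-hydroxy-6,10-dimethyldodeca-6,10-dienoate
Product: 12 methyl (3R,6E,10E)-3-[(tert-butyldimethylsilyl)oxy]-6,10-dimethyl-12-(phenylsulfonyl)dodeca-6,10-dienoate, via allylic bromide 11 (not isolated)
Conditions: CBr4, PPh3, CH2Cl2, 0 °C; then PhSO2Na, DMF, rt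
Reagents that add atoms: sodium benzenesulfinate, [Na+].[O-]S(=O)c1ccccc1
Why: Appel bromination followed by S-alkylation of the sulfinate (SN2 at the primary allylic carbon) installs the carbanion-stabilising group at C6 with the (E)-alkene unchanged.

Step 9
Reactants: 12 methyl (3R,6E,10E)-3-[(tert-butyldimethylsilyl)oxy]-6,10-dimethyl-12-(phenylsulfonyl)dodeca-6,10-dienoate
Product: 13 (3R,6E,10E)-3-[(tert-butyldimethylsilyl)oxy]-6,10-dimethyl-12-(phenylsulfonyl)dodeca-6,10-dienal
Conditions: DIBAL-H (1.1 equiv), CH2Cl2, −78 °C; Rochelle salt work-up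
Reagents that add atoms: none
Why: Partial reduction of the methyl ester stops at the aldehyde because the tetrahedral aluminium hemiacetal is stable at −78 °C.

Step 10
Reactants: 13 (3R,6E,10E)-3-[(tert-butyldimethylsilyl)oxy]-6,10-dimethyl-12-(phenylsulfonyl)dodeca-6,10-dienal; 14 ethyl 2-[bis(2,2,2-trifluoroethoxy)phosphoryl]propanoate
Product: 16 ethyl (2Z,5R,8E,12E)-5-[(tert-butyldimethylsilyl)oxy]-2,8,12-trimethyl-14-(phenylsulfonyl)tetradeca-2,8,12-trienoate, via potassium phosphonate carbanion 15 (not isolated)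
Conditions: 14, KHMDS, 18-crown-6, THF, −78 °C; then 13, −78 °C
Reagents that add atoms: none
Why: Still–Gennari olefination: fast, irreversible elimination from the kinetically formed adduct of the electron-poor phosphonate should place the ester cis to the chain and so give the C3=C4 (Z) trisubstituted alkene.

Step 11
Reactants: 16 ethyl (2Z,5R,8E,12E)-5-[(tert-butyldimethylsilyl)oxy]-2,8,12-trimethyl-14-(phenylsulfonyl)tetradeca-2,8,12-trienoate
Product: 17 (2Z,5R,8E,12E)-5-[(tert-butyldimethylsilyl)oxy]-2,8,12-trimethyl-14-(phenylsulfonyl)tetradeca-2,8,12-trien-1-ol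
Conditions: DIBAL-H (2.5 equiv), CH2Cl2, −78 °C
Reagents that add atoms: none
Why: 1,2-Reduction of the enoate to the allylic alcohol does not touch the alkene geometry or the sulfone.

Step 12
Reactants: 17 (2Z,5R,8E,12E)-5-[(tert-butyldimethylsilyl)oxy]-2,8,12-trimethyl-14-(phenylsulfonyl)tetradeca-2,8,12-trien-1-ol
Product: 18 tert-butyl{[(2Z,5R,8E,12E)-1-chloro-2,8,12-trimethyl-14-(phenylsulfonyl)tetradeca-2,8,12-trien-5-yl]oxy}dimethylsilane
Conditions: NCS, Me2S, CH2Cl2, −20 → 0 °C
Reagents that add atoms: N-chlorosuccinimide, ClN1C(=O)CCC1=O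
Why: Corey–Kim chlorination converts the allylic alcohol into the chloride by SN2 on the alkoxysulfonium ion, without allylic shift or Z/E isomerisation.

Step 13
Reactants: 18 tert-butyl{[(2Z,5R,8E,12E)-1-chloro-2,8,12-trimethyl-14-(phenylsulfonyl)tetradeca-2,8,12-trien-5-yl]oxy}dimethylsilane
Product: 19 tert-butyldimethyl{[(1R,3Z,7E,11E)-4,8,12-trimethyl-6-(phenylsulfonyl)cyclotetradeca-3,7,11-trien-1-yl]oxy}silane (both C6 epimers)
Conditions: KHMDS, THF, −78 → 0 °C, slow addition of 18 (final concentration about 2 mM)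
Reagents that add atoms: none
Why: Intramolecular SN2 alkylation of the sulfonyl-stabilised allylic carbanion by the primary allylic chloride under high dilution should close the 14-membered ring at C5–C6 (14-exo-tet) with retention of the C3=C4 (Z) geometry, and the C6 epimers converge in step 14.

Step 14
Reactants: 19 tert-butyldimethyl{[(1R,3Z,7E,11E)-4,8,12-trimethyl-6-(phenylsulfonyl)cyclotetradeca-3,7,11-trien-1-yl]oxy}silane
Product: 20 tert-butyldimethyl{[(1R,3Z,7E,11E)-4,8,12-trimethylcyclotetradeca-3,7,11-trien-1-yl]oxy}silane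
Conditions: PdCl2(dppp) (cat.), LiBHEt3, THF, 0 °C
Reagents that add atoms: none
Why: Palladium-catalysed reductive desulfonylation: hydride should attack the π-allylpalladium intermediate at its less substituted terminus C6, which keeps the C7=C8 alkene in place.

Step 15
Reactants: 20 tert-butyldimethyl{[(1R,3Z,7E,11E)-4,8,12-trimethylcyclotetradeca-3,7,11-trien-1-yl]oxy}silane
Product: 21 (1R,3Z,7E,11E)-4,8,12-trimethylcyclotetradeca-3,7,11-trien-1-ol
Conditions: TBAF, THF, rt
Reagents that add atoms: none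
Why: Fluoride-induced desilylation frees the ring carbinol without affecting the alkenes.

Step 16
Reactants: 21 (1R,3Z,7E,11E)-4,8,12-trimethylcyclotetradeca-3,7,11-trien-1-ol
Product: 22 (1S,3Z,7E,11E)-4,8,12-trimethylcyclotetradeca-3,7,11-trien-1-yl 2,4,6-tri(propan-2-yl)benzoate
Conditions: 2,4,6-triisopropylbenzoic acid, PPh3, DIAD, THF, 0 °C → rt
Reagents that add atoms: 2,4,6-triisopropylbenzoic acid, CC(C)c1cc(C(C)C)c(C(=O)O)c(C(C)C)c1
Why: Mitsunobu esterification inverts C1 by SN2 displacement of the activated alcohol and gives the hindered (1S)-benzoate that can be lithiated at C1 without attack on the carbonyl group.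

Step 17
Reactants: 23 but-3-en-1-ylmagnesium bromide
Product: 25 2-(but-3-en-1-yl)-5,5-dimethyl-1,3,2-dioxaborinane, via dimethyl but-3-en-1-ylboronate 24 (not isolated)
Conditions: B(OMe)3, THF, −78 °C → rt; then neopentyl glycol, rt, volatiles removed
Reagents that add atoms: trimethyl borate, COB(OC)OC; neopentyl glycol, OCC(C)(C)CO
Why: Borylation of the Grignard reagent with trimethyl borate followed by transesterification gives the six-membered cyclic ester, which is the least hindered stable boronic ester.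

Step 18
Reactants: 25 2-(but-3-en-1-yl)-5,5-dimethyl-1,3,2-dioxaborinane; 26 methacrolein
Product: 27 (2E)-5-(5,5-dimethyl-1,3,2-dioxaborinan-2-yl)-2-methylpent-2-enal
Conditions: Hoveyda–Grubbs II catalyst (cat.), excess 26, CH2Cl2, 40 °C
Reagents that add atoms: none
Why: Olefin cross-metathesis of a terminal alkene with the 1,1-disubstituted enal should give the thermodynamically favoured (E)-trisubstituted enal, which sets the side-chain alkene geometry.

Step 19
Reactants: 27 (2E)-5-(5,5-dimethyl-1,3,2-dioxaborinan-2-yl)-2-methylpent-2-enal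
Product: 28 (2E)-5-(5,5-dimethyl-1,3,2-dioxaborinan-2-yl)-2-methylpent-2-en-1-ol
Conditions: NaBH4, CeCl3·7H2O, MeOH, 0 °C
Reagents that add atoms: none
Why: Luche reduction gives clean 1,2-reduction of the enal and leaves the boronic ester intact.

Step 20
Reactants: 28 (2E)-5-(5,5-dimethyl-1,3,2-dioxaborinan-2-yl)-2-methylpent-2-en-1-ol
Product: 29 tert-butyl{[(2E)-5-(5,5-dimethyl-1,3,2-dioxaborinan-2-yl)-2-methylpent-2-en-1-yl]oxy}dimethylsilane
Conditions: TBSCl, imidazole, CH2Cl2, rt
Reagents that add atoms: tert-butyldimethylsilyl chloride, CC(C)(C)[Si](C)(C)Cl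
Why: Silylation masks the allylic alcohol against the organolithium reagents of steps 21 and 22.

Step 21
Reactants: 29 tert-butyl{[(2E)-5-(5,5-dimethyl-1,3,2-dioxaborinan-2-yl)-2-methylpent-2-en-1-yl]oxy}dimethylsilane; 30 ethyl 2,4,6-tri(propan-2-yl)benzoate
Product: 33 tert-butyl{[(2E,6R)-6-(5,5-dimethyl-1,3,2-dioxaborinan-2-yl)-2-methylhept-2-en-1-yl]oxy}dimethylsilane, via lithiated ethyl benzoate 31 (not isolated), via boronate complex 32 (not isolated)
Conditions: 30, (−)-sparteine, sBuLi, Et2O, −78 °C; then 29, −78 °C; then warm to reflux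
Reagents that add atoms: none
Why: Lithiation–borylation homologation: sparteine-directed deprotonation gives the (S)-lithiated benzoate, which is borylated with retention and then undergoes 1,2-migration of the primary alkyl group with inversion at the carbenoid carbon, so that the reagent alone sets C15 as (R).

Step 22
Reactants: 22 (1S,3Z,7E,11E)-4,8,12-trimethylcyclotetradeca-3,7,11-trien-1-yl 2,4,6-tri(propan-2-yl)benzoate; 33 tert-butyl{[(2E,6R)-6-(5,5-dimethyl-1,3,2-dioxaborinan-2-yl)-2-methylhept-2-en-1-yl]oxy}dimethylsilane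
Product: 37 tert-butyl{[(2E,6R)-6-[(1S,3Z,7E,11E)-1-hydroxy-4,8,12-trimethylcyclotetradeca-3,7,11-trien-1-yl]-2-methylhept-2-en-1-yl]oxy}dimethylsilane, via lithiated macrocyclic benzoate 34 (not isolated), via boronate complex 35 (not isolated), via tertiary boronic ester 36 (not isolated)
Conditions: 22, sBuLi, TMEDA, CPME, −60 °C; then 33, −60 → 40 °C; then NaOH, H2O2, THF/H2O, 0 °C → rt
Reagents that add atoms: hydrogen peroxide, OO
Why: Proposed new method: sBuLi/TMEDA should remove the C1–H of 22 with retention (the benzoate carbonyl directs the base and stabilises the configurationally stable tertiary α-oxy organolithium 34), 33 borylates it with retention to give ate complex 35, and the sec-alkyl group C15 then shifts from boron to C1 antiperiplanar to the departing benzoate (inversion at C1, retention at C15) to give 36, whose C–B bond is oxidised with retention. The closest known reaction type is the lithiation–borylation of secondary dialkyl 2,4,6-triisopropylbenzoates with primary or aryl neopentyl glycol boronic esters and of benzylic carbamates with secondary boronic esters; the extension is the union of an unactivated tertiary carbenoid with an α-branched boronic ester, for which the small neopentyl glycol ester and the good benzoate leaving group are chosen. No ring is closed in this step. C1 is controlled by stereospecific transfer from the (1S)-benzoate stereocentre and C15 by the stereoretentive 1,2-shift, so neither centre depends on telling apart the two nearly equal ring arms at a trigonal C1. The step needs α-oxy lithiation to outrun allylic deprotonation, which the complex-induced proximity effect of the benzoate at −60 °C should secure, and carbon migration to outrun oxygen migration, which the higher migratory aptitude of the sec-alkyl group should secure.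

Step 23
Reactants: 37 tert-butyl{[(2E,6R)-6-[(1S,3Z,7E,11E)-1-hydroxy-4,8,12-trimethylcyclotetradeca-3,7,11-trien-1-yl]-2-methylhept-2-en-1-yl]oxy}dimethylsilane
Product: 38 (1S,3Z,7E,11E)-1-[(2R,5E)-7-hydroxy-6-methylhept-5-en-2-yl]-4,8,12-trimethylcyclotetradeca-3,7,11-trien-1-ol
Conditions: TBAF, THF, 0 °C → rt
Reagents that add atoms: none
Why: Fluoride-induced desilylation of the primary allylic silyl ether releases the target without touching the tertiary alcohol or the alkenes.

**Compound list**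

1 | geraniol | CC(C)=CCC/C(C)=C/CO | starting material
2 | geranyl 4-methoxybenzyl ether | CC(C)=CCC/C(C)=C/COCc1ccc(OC)cc1 | intermediate
3 | (2E,6E)-8-[(4-methoxybenzyl)oxy]-2,6-dimethylocta-2,6-dien-1-ol | OC/C(C)=C/CC/C(C)=C/COCc1ccc(OC)cc1 | intermediate
4 | 1-({[(2E,6E)-8-bromo-3,7-dimethylocta-2,6-dien-1-yl]oxy}methyl)-4-methoxybenzene | BrC/C(C)=C/CC/C(C)=C/COCc1ccc(OC)cc1 | intermediate
5 | methyl acetoacetate | COC(=O)CC(C)=O | starting material
6 | sodium lithium dianion of methyl acetoacetate | COC(=O)[CH-]C(=O)[CH2-].[Na+].[Li+] | intermediate (not isolated)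
7 | methyl (6E,10E)-12-[(4-methoxybenzyl)oxy]-6,10-dimethyl-3-oxododeca-6,10-dienoate | COC(=O)CC(=O)CC/C(C)=C/CC/C(C)=C/COCc1ccc(OC)cc1 | intermediate
8 | methyl (3R,6E,10E)-3-hydroxy-12-[(4-methoxybenzyl)oxy]-6,10-dimethyldodeca-6,10-dienoate | COC(=O)C[C@H](O)CC/C(C)=C/CC/C(C)=C/COCc1ccc(OC)cc1 | intermediate
9 | methyl (3R,6E,10E)-3-[(tert-butyldimethylsilyl)oxy]-12-[(4-methoxybenzyl)oxy]-6,10-dimethyldodeca-6,10-dienoate | COC(=O)C[C@H](O[Si](C)(C)C(C)(C)C)CC/C(C)=C/CC/C(C)=C/COCc1ccc(OC)cc1 | intermediate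
10 | methyl (3R,6E,10E)-3-[(tert-butyldimethylsilyl)oxy]-12-hydroxy-6,10-dimethyldodeca-6,10-dienoate | COC(=O)C[C@H](O[Si](C)(C)C(C)(C)C)CC/C(C)=C/CC/C(C)=C/CO | intermediate
11 | methyl (3R,6E,10E)-12-bromo-3-[(tert-butyldimethylsilyl)oxy]-6,10-dimethyldodeca-6,10-dienoate | COC(=O)C[C@H](O[Si](C)(C)C(C)(C)C)CC/C(C)=C/CC/C(C)=C/CBr | intermediate (not isolated)
12 | methyl (3R,6E,10E)-3-[(tert-butyldimethylsilyl)oxy]-6,10-dimethyl-12-(phenylsulfonyl)dodeca-6,10-dienoate | COC(=O)C[C@H](O[Si](C)(C)C(C)(C)C)CC/C(C)=C/CC/C(C)=C/CS(=O)(=O)c1ccccc1 | intermediate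
13 | (3R,6E,10E)-3-[(tert-butyldimethylsilyl)oxy]-6,10-dimethyl-12-(phenylsulfonyl)dodeca-6,10-dienal | O=CC[C@H](O[Si](C)(C)C(C)(C)C)CC/C(C)=C/CC/C(C)=C/CS(=O)(=O)c1ccccc1 | intermediate
14 | ethyl 2-[bis(2,2,2-trifluoroethoxy)phosphoryl]propanoate | CCOC(=O)C(C)P(=O)(OCC(F)(F)F)OCC(F)(F)F | starting material
15 | potassium carbanion of 14 | CCOC(=O)[C-](C)P(=O)(OCC(F)(F)F)OCC(F)(F)F.[K+] | intermediate (not isolated)
16 | ethyl (2Z,5R,8E,12E)-5-[(tert-butyldimethylsilyl)oxy]-2,8,12-trimethyl-14-(phenylsulfonyl)tetradeca-2,8,12-trienoate | CCOC(=O)/C(C)=C\C[C@H](O[Si](C)(C)C(C)(C)C)CC/C(C)=C/CC/C(C)=C/CS(=O)(=O)c1ccccc1 | intermediate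
17 | (2Z,5R,8E,12E)-5-[(tert-butyldimethylsilyl)oxy]-2,8,12-trimethyl-14-(phenylsulfonyl)tetradeca-2,8,12-trien-1-ol | OC/C(C)=C\C[C@H](O[Si](C)(C)C(C)(C)C)CC/C(C)=C/CC/C(C)=C/CS(=O)(=O)c1ccccc1 | intermediate
18 | tert-butyl{[(2Z,5R,8E,12E)-1-chloro-2,8,12-trimethyl-14-(phenylsulfonyl)tetradeca-2,8,12-trien-5-yl]oxy}dimethylsilane | ClC/C(C)=C\C[C@H](O[Si](C)(C)C(C)(C)C)CC/C(C)=C/CC/C(C)=C/CS(=O)(=O)c1ccccc1 | intermediate
19 | tert-butyldimethyl{[(1R,3Z,7E,11E)-4,8,12-trimethyl-6-(phenylsulfonyl)cyclotetradeca-3,7,11-trien-1-yl]oxy}silane (both C6 epimers) | C/C1=C/C[C@H](O[Si](C)(C)C(C)(C)C)CC/C(C)=C/CC/C(C)=C/C(S(=O)(=O)c2ccccc2)C1 | intermediate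
20 | tert-butyldimethyl{[(1R,3Z,7E,11E)-4,8,12-trimethylcyclotetradeca-3,7,11-trien-1-yl]oxy}silane | C/C1=C/C[C@H](O[Si](C)(C)C(C)(C)C)CC/C(C)=C/CC/C(C)=C/CC1 | intermediate
21 | (1R,3Z,7E,11E)-4,8,12-trimethylcyclotetradeca-3,7,11-trien-1-ol | C/C1=C/C[C@H](O)CC/C(C)=C/CC/C(C)=C/CC1 | intermediate
22 | (1S,3Z,7E,11E)-4,8,12-trimethylcyclotetradeca-3,7,11-trien-1-yl 2,4,6-tri(propan-2-yl)benzoate | C/C1=C/C[C@@H](OC(=O)c2c(C(C)C)cc(C(C)C)cc2C(C)C)CC/C(C)=C/CC/C(C)=C/CC1 | intermediate
23 | but-3-en-1-ylmagnesium bromide | C=CCC[Mg]Br | starting material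
24 | dimethyl but-3-en-1-ylboronate | C=CCCB(OC)OC | intermediate (not isolated)
25 | 2-(but-3-en-1-yl)-5,5-dimethyl-1,3,2-dioxaborinane | C=CCCB1OCC(C)(C)CO1 | intermediate
26 | methacrolein | CC(=C)C=O | starting material
27 | (2E)-5-(5,5-dimethyl-1,3,2-dioxaborinan-2-yl)-2-methylpent-2-enal | O=C/C(C)=C/CCB1OCC(C)(C)CO1 | intermediate
28 | (2E)-5-(5,5-dimethyl-1,3,2-dioxaborinan-2-yl)-2-methylpent-2-en-1-ol | OC/C(C)=C/CCB1OCC(C)(C)CO1 | intermediate
29 | tert-butyl{[(2E)-5-(5,5-dimethyl-1,3,2-dioxaborinan-2-yl)-2-methylpent-2-en-1-yl]oxy}dimethylsilane | CC(C)(C)[Si](C)(C)OC/C(C)=C/CCB1OCC(C)(C)CO1 | intermediate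
30 | ethyl 2,4,6-tri(propan-2-yl)benzoate | CCOC(=O)c1c(C(C)C)cc(C(C)C)cc1C(C)C | starting material
31 | (1S)-1-lithioethyl 2,4,6-tri(propan-2-yl)benzoate (sparteine complex; ligand not drawn) | C[C@H]([Li])OC(=O)c1c(C(C)C)cc(C(C)C)cc1C(C)C | intermediate (not isolated)
32 | lithium boronate complex of 31 and 29 (carbenoid carbon S) | C[C@H]([B-]1(CC/C=C(\C)CO[Si](C)(C)C(C)(C)C)OCC(C)(C)CO1)OC(=O)c2c(C(C)C)cc(C(C)C)cc2C(C)C.[Li+] | intermediate (not isolated)
33 | tert-butyl{[(2E,6R)-6-(5,5-dimethyl-1,3,2-dioxaborinan-2-yl)-2-methylhept-2-en-1-yl]oxy}dimethylsilane | C[C@H](CC/C=C(\C)CO[Si](C)(C)C(C)(C)C)B1OCC(C)(C)CO1 | intermediate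
34 | (1S,3Z,7E,11E)-1-lithio-4,8,12-trimethylcyclotetradeca-3,7,11-trien-1-yl 2,4,6-tri(propan-2-yl)benzoate | C/C1=C/C[C@@]([Li])(OC(=O)c2c(C(C)C)cc(C(C)C)cc2C(C)C)CC/C(C)=C/CC/C(C)=C/CC1 | intermediate (not isolated)
35 | lithium boronate complex of 34 and 33 (boron bound to C1 and C15) | C/C1=C/C[C@@]([B-]2([C@H](C)CC/C=C(\C)CO[Si](C)(C)C(C)(C)C)OCC(C)(C)CO2)(OC(=O)c3c(C(C)C)cc(C(C)C)cc3C(C)C)CC/C(C)=C/CC/C(C)=C/CC1.[Li+] | intermediate (not isolated)
36 | tertiary boronic ester: 37 with the 5,5-dimethyl-1,3,2-dioxaborinan-2-yl group in place of OH at C1 (same spatial arrangement) | C/C1=C/C[C@](B2OCC(C)(C)CO2)([C@H](C)CC/C=C(\C)CO[Si](C)(C)C(C)(C)C)CC/C(C)=C/CC/C(C)=C/CC1 | intermediate (not isolated)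
37 | tert-butyl{[(2E,6R)-6-[(1S,3Z,7E,11E)-1-hydroxy-4,8,12-trimethylcyclotetradeca-3,7,11-trien-1-yl]-2-methylhept-2-en-1-yl]oxy}dimethylsilane | C/C1=C/C[C@](O)([C@H](C)CC/C=C(\C)CO[Si](C)(C)C(C)(C)C)CC/C(C)=C/CC/C(C)=C/CC1 | intermediate
38 | (1S,3Z,7E,11E)-1-[(2R,5E)-7-hydroxy-6-methylhept-5-en-2-yl]-4,8,12-trimethylcyclotetradeca-3,7,11-trien-1-ol | C/C1=C/C[C@](O)([C@H](C)CC/C=C(\C)CO)CC/C(C)=C/CC/C(C)=C/CC1 | target

**Step count and risks**

Total step count: 23 (steps 1–16 ring fragment, steps 17–21 side chain, steps 22–23 union and deprotection).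
Longest linear sequence: 18 steps (steps 1–16, 22, 23, from geraniol).

Steps most likely to fail:

1. Step 22 (proposed new method). The ate complex between the hindered tertiary carbenoid and the α-branched boronic ester may form too slowly at −60 °C, so that the lithiated benzoate decomposes or is simply reprotonated. Competing allylic lithiation or migration of a boron-bound oxygen instead of C15 are further risks. The fallback uses known carbonyl-addition chemistry; it sets out from 21 and 33 and comes back at 37.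
   - From 21, buffered Dess–Martin oxidation (NaHCO3, CH2Cl2, 0 °C) would give (3Z,7E,11E)-4,8,12-trimethylcyclotetradeca-3,7,11-trien-1-one F1.
   - From 33, NaOH/H2O2 would give (2R,5E)-7-[(tert-butyldimethylsilyl)oxy]-6-methylhept-5-en-2-ol F2, and I2/PPh3/imidazole (inversion) would give tert-butyl{[(2E,6S)-6-iodo-2-methylhept-2-en-1-yl]oxy}dimethylsilane F3.
   - Magnesium insertion would give [(5E)-7-[(tert-butyldimethylsilyl)oxy]-6-methylhept-5-en-2-yl]magnesium iodide F4. In the presence of anhydrous CeCl3 (THF, −78 °C) it should add to the enolisable ketone F1 to give 37 together with its C1 and C15 stereoisomers.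
   - Neither centre is controlled in this mode, so 37 would have to be isolated by preparative chromatography on a chiral phase before step 23.

2. Step 13. Intermolecular alkylation to oligomers may outrun closure of the 14-membered ring, or the hindered sulfonyl carbanion may consume the (Z)-allylic chloride by elimination or SN2′ attack. The fallback closes the ring with the smaller and more nucleophilic α-thio allyl carbanion and removes sulfur by dissolving-metal C–S cleavage; it sets out from 10 and comes back at 20, so that step 14 is not needed.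
   - PhSSPh/Bu3P would convert 10 into methyl (3R,6E,10E)-3-[(tert-butyldimethylsilyl)oxy]-6,10-dimethyl-12-(phenylsulfanyl)dodeca-6,10-dienoate F5.
   - DIBAL-H (−78 °C) would give (3R,6E,10E)-3-[(tert-butyldimethylsilyl)oxy]-6,10-dimethyl-12-(phenylsulfanyl)dodeca-6,10-dienal F6.
   - Still–Gennari olefination with 14 would give ethyl (2Z,5R,8E,12E)-5-[(tert-butyldimethylsilyl)oxy]-2,8,12-trimethyl-14-(phenylsulfanyl)tetradeca-2,8,12-trienoate F7.
   - DIBAL-H would give (2Z,5R,8E,12E)-5-[(tert-butyldimethylsilyl)oxy]-2,8,12-trimethyl-14-(phenylsulfanyl)tetradeca-2,8,12-trien-1-ol F8.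
   - MsCl/LiCl/2,4,6-collidine (DMF, 0 °C) would give tert-butyl{[(2Z,5R,8E,12E)-1-chloro-2,8,12-trimethyl-14-(phenylsulfanyl)tetradeca-2,8,12-trien-5-yl]oxy}dimethylsilane F9.
   - nBuLi/DABCO (THF, −78 °C, high dilution) would give tert-butyldimethyl{[(1R,3Z,7E,11E)-4,8,12-trimethyl-6-(phenylsulfanyl)cyclotetradeca-3,7,11-trien-1-yl]oxy}silane F10.
   - Li/EtNH2 (−78 °C) would cleave the allylic C–S bond to give 20.

3. Step 16. The hindered carboxylate is a slow nucleophile, so the activated alcohol may eliminate across the allylic C2–H to a conjugated diene, or substitution may stay incomplete. The fallback separates inversion from acylation; it sets out from 21 and comes back at 22.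
   - Mitsunobu reaction with 4-nitrobenzoic acid (PPh3, DIAD, THF) would give (1S,3Z,7E,11E)-4,8,12-trimethylcyclotetradeca-3,7,11-trien-1-yl 4-nitrobenzoate F11.
   - K2CO3/MeOH would give (1S,3Z,7E,11E)-4,8,12-trimethylcyclotetradeca-3,7,11-trien-1-ol F12.
   - KHMDS followed by 2,4,6-triisopropylbenzoyl chloride (THF, 0 → 50 °C) would acylate the alkoxide with retention to give 22.

**Further compounds**

F1 | step 22 | (3Z,7E,11E)-4,8,12-trimethylcyclotetradeca-3,7,11-trien-1-one | C/C1=C/CC(=O)CC/C(C)=C/CC/C(C)=C/CC1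
F2 | step 22 | (2R,5E)-7-[(tert-butyldimethylsilyl)oxy]-6-methylhept-5-en-2-ol | C[C@@H](O)CC/C=C(\C)CO[Si](C)(C)C(C)(C)C
F3 | step 22 | tert-butyl{[(2E,6S)-6-iodo-2-methylhept-2-en-1-yl]oxy}dimethylsilane | C[C@H](I)CC/C=C(\C)CO[Si](C)(C)C(C)(C)C
F4 | step 22 | [(5E)-7-[(tert-butyldimethylsilyl)oxy]-6-methylhept-5-en-2-yl]magnesium iodide (racemic at the metal-bearing carbon) | CC([Mg]I)CC/C=C(\C)CO[Si](C)(C)C(C)(C)C
F5 | step 13 | methyl (3R,6E,10E)-3-[(tert-butyldimethylsilyl)oxy]-6,10-dimethyl-12-(phenylsulfanyl)dodeca-6,10-dienoate | COC(=O)C[C@H](O[Si](C)(C)C(C)(C)C)CC/C(C)=C/CC/C(C)=C/CSc1ccccc1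
F6 | step 13 | (3R,6E,10E)-3-[(tert-butyldimethylsilyl)oxy]-6,10-dimethyl-12-(phenylsulfanyl)dodeca-6,10-dienal | O=CC[C@H](O[Si](C)(C)C(C)(C)C)CC/C(C)=C/CC/C(C)=C/CSc1ccccc1
F7 | step 13 | ethyl (2Z,5R,8E,12E)-5-[(tert-butyldimethylsilyl)oxy]-2,8,12-trimethyl-14-(phenylsulfanyl)tetradeca-2,8,12-trienoate | CCOC(=O)/C(C)=C\C[C@H](O[Si](C)(C)C(C)(C)C)CC/C(C)=C/CC/C(C)=C/CSc1ccccc1
F8 | step 13 | (2Z,5R,8E,12E)-5-[(tert-butyldimethylsilyl)oxy]-2,8,12-trimethyl-14-(phenylsulfanyl)tetradeca-2,8,12-trien-1-ol | OC/C(C)=C\C[C@H](O[Si](C)(C)C(C)(C)C)CC/C(C)=C/CC/C(C)=C/CSc1ccccc1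
F9 | step 13 | tert-butyl{[(2Z,5R,8E,12E)-1-chloro-2,8,12-trimethyl-14-(phenylsulfanyl)tetradeca-2,8,12-trien-5-yl]oxy}dimethylsilane | ClC/C(C)=C\C[C@H](O[Si](C)(C)C(C)(C)C)CC/C(C)=C/CC/C(C)=C/CSc1ccccc1
F10 | step 13 | tert-butyldimethyl{[(1R,3Z,7E,11E)-4,8,12-trimethyl-6-(phenylsulfanyl)cyclotetradeca-3,7,11-trien-1-yl]oxy}silane (both C6 epimers) | C/C1=C/C[C@H](O[Si](C)(C)C(C)(C)C)CC/C(C)=C/CC/C(C)=C/C(Sc2ccccc2)C1
F11 | step 16 | (1S,3Z,7E,11E)-4,8,12-trimethylcyclotetradeca-3,7,11-trien-1-yl 4-nitrobenzoate | C/C1=C/C[C@@H](OC(=O)c2ccc([N+](=O)[O-])cc2)CC/C(C)=C/CC/C(C)=C/CC1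
F12 | step 16 | (1S,3Z,7E,11E)-4,8,12-trimethylcyclotetradeca-3,7,11-trien-1-ol | C/C1=C/C[C@@H](O)CC/C(C)=C/CC/C(C)=C/CC1
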